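**Retrosynthetic overview**

1. The target is a cyclohexane (C5–C10, elemanolide numbering) with a trans-fused α-methylene-γ-lactone (O–C6, C7, C11=C13, C12); the substituents on C5–C8 are all equatorial, and C9 is a neopentyl CH2 on the quaternary C10 (vinyl, CH2OAc).
2. Key disconnection: C6–C7 and C8–C9 (and the lactone C–O bond) are formed in one chromium-mediated Barbier cascade from lactol 12 (C9–C10–C5–C6: iodide plus masked aldehyde) and butenolide 19 (C7–C8 plus C11–C13: masked formyl acrylate); the cyclohexane and the γ-lactone ring both form in that step.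
3. Enabling feature: C7 is the γ-carbon of a 2-carboxyallyl unit (C13=C11–C12) and lies between the two carbinol carbons C6 and C8, so a 3-(bromomethyl)-5-alkoxybutenolide maps onto C7/C8/C11–C13; its temporary ring fixes the allyl geometry and hides C8 as an acetal that the new C6 alkoxide releases.
4. Lactol 12 (C5 and C10 stereocentres) comes from a 5-menthyloxybutenolide by anti conjugate addition, aldol/dehydration and deconjugative iodomethylation, then reduction and lactol formation; 19 comes from furan-3-ylmethanol by photooxygenation.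
5. Endgame: diacetylation, then allylic oxidation of the isopropenyl group to the acrolein unit.

Key step: step 10

Remark on the chemistry: "menthyloxy" means [(1S,2R,5S)-5-methyl-2-(propan-2-yl)cyclohexyl]oxy; acetal and lactol centres that are lost later (in 12, 17–21) are carried as mixtures, and 19 is used as the racemate.

**Route**

Step 1
Reactants: 1 5-hydroxyfuran-2(5H)-one; 2 (+)-menthol
Product: 3 (5S)-5-(menthyloxy)furan-2(5H)-one
Conditions: p-TsOH (cat.), toluene, reflux (Dean–Stark); crystallisation from petroleum ether, mother liquor re-equilibrated with acid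
Reagents that add atoms: none
Why: Acid-catalysed acetalisation of the pseudo-acid; the acetal centre epimerises under the conditions and the (5S) epimer, the mirror image of the well-known crystalline (5R)-(−)-menthyloxy butenolide, should crystallise out, which sets the absolute configuration of the route.

Step 2
Reactants: 3
Product: 5 (3R,4R,5S)-3-(1-hydroxyethyl)-5-(menthyloxy)-4-(prop-1-en-2-yl)oxolan-2-one (carbinol epimers), via bromomagnesium enolate 4 (not isolated)
Conditions: CH2=C(CH3)MgBr (1.5 equiv), CuBr·SMe2 (20 mol %), THF, −78 °C; then CH3CHO, −78 °C; aq. NH4Cl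
Reagents that add atoms: isopropenylmagnesium bromide, C=C(C)[Mg]Br; acetaldehyde, CC=O
Why: Copper-catalysed conjugate addition of the Grignard reagent should occur anti to the menthyloxy group and set C5, and the enolate is trapped in a tandem aldol reaction anti to the new isopropenyl group (this carbinol centre is lost in step 3).

Step 3
Reactants: 5
Product: 7 (3E,4S,5S)-3-ethylidene-5-(menthyloxy)-4-(prop-1-en-2-yl)oxolan-2-one, via mesylate 6 (not isolated)
Conditions: MsCl, Et3N, CH2Cl2, 0 °C; then DBU, rt
Reagents that add atoms: none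
Why: Mesylation and E1cB elimination through the acidic lactone α-hydrogen complete an aldol condensation to the conjugated ethylidene lactone; no stereocentre is formed and C5 is not touched.

Step 4
Reactants: 7
Product: 9 (3S,4S,5S)-3-ethenyl-3-(iodomethyl)-5-(menthyloxy)-4-(prop-1-en-2-yl)oxolan-2-one, via lithium dienolate 8 (not isolated)
Conditions: LiN(i-Pr)2 (1.1 equiv), THF–DMPU, −78 °C; CH2I2 (3 equiv), −78 → −20 °C
Reagents that add atoms: diiodomethane, ICI
Why: Deconjugative α-alkylation of the extended dienolate (γ-deprotonation, kinetic attack at the α-carbon) should create the quaternary C10 with its vinyl group and the neopentyl iodide in one step, the electrophile entering anti to the neighbouring isopropenyl group.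

Step 5
Reactants: 9
Product: 10 (2S,3S)-2-ethenyl-2-(iodomethyl)-3-(prop-1-en-2-yl)butane-1,4-diol
Conditions: LiBH4, THF, 0 °C → rt; aq. NH4Cl
Reagents that add atoms: none
Why: Hydride reduction of the pseudo-ester reduces both the lactone carbonyl (C14) and the unmasked aldehyde (C6) to the 1,4-diol and releases the auxiliary as menthol, while the neopentyl iodide is inert to SN2 attack by hydride.

Step 6
Reactants: 10
Product: 12 (3S,4S)-4-ethenyl-4-(iodomethyl)-3-(prop-1-en-2-yl)oxolan-2-ol (lactol, both anomers), via hydroxy aldehyde 11 (not isolated)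
Conditions: IBX (2-iodoxybenzoic acid, 1.2 equiv), DMSO, rt
Reagents that add atoms: none
Why: IBX oxidation of a 1,4-diol stops at the γ-lactol; the CH2OH on the methine carbon (C6) should be oxidised in preference to the neopentyl CH2OH (C14), and ring closure of 11 protects the epimerisable β,γ-unsaturated aldehyde under neutral conditions.

Step 7
Reactants: 13 furan-3-ylmethanol
Product: 16 [2-(trimethylsilyl)furan-3-yl]methanol, via dilithio species 14 (not isolated), via bis-silyl compound 15 (not isolated)
Conditions: n-BuLi (2.2 equiv), DME, 0 °C; Me3SiCl (2.3 equiv), 0 °C → rt; then K2CO3 (cat.), MeOH, rt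
Reagents that add atoms: chlorotrimethylsilane, C[Si](C)(C)Cl
Why: Alkoxide-directed ortho-lithiation of the furan at C2 (between the ring oxygen and the CH2OLi group) followed by C-silylation; the O-silyl group is cleaved by methanolysis.

Step 8
Reactants: 16
Product: 18 3-(hydroxymethyl)-5-methoxyfuran-2(5H)-one (racemic), via hydroxybutenolide 17 (not isolated)
Conditions: O2, hν (visible), tetraphenylporphyrin (cat.), CH2Cl2–MeOH, −78 °C; then p-TsOH (cat.), MeOH, rt
Reagents that add atoms: dioxygen, O=O; methanol, CO
Why: Regiospecific photooxygenation of a 2-silylfuran ([4+2] addition of singlet oxygen, then silyl migration with O–O cleavage) places the carbonyl at the former silylated carbon, and acid-catalysed methanolysis turns the γ-hydroxybutenolide into its pseudo-ester.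

Step 9
Reactants: 18
Product: 19 3-(bromomethyl)-5-methoxyfuran-2(5H)-one (racemic)
Conditions: CBr4, PPh3, CH2Cl2, 0 °C
Reagents that add atoms: tetrabromomethane, BrC(Br)(Br)Br
Why: Appel bromination of the primary allylic alcohol under neutral conditions should leave the acetal untouched.

Step 10
Reactants: 12 lactol; 19 butenolide bromide (2.5 equiv)
Product: 22 (3aR,4S,6R,7S,7aR)-6-ethenyl-4-hydroxy-6-(hydroxymethyl)-3-methylidene-7-(prop-1-en-2-yl)hexahydro-1-benzofuran-2(3H)-one, via allylation adduct 20 (not isolated), via aldehyde lactone 21 (not isolated)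
Conditions: CrCl2 (10 equiv, 0.5 M), cyanocobalamin (C63H88CoN14O14P, 10 mol %), DMF, rt, 1 h; then 19 in THF added over 2 h, rt; aq. NH4Cl
Reagents that add atoms: none
Why: Proposed new method: a double Barbier cascade on chromium relayed by a translactonisation, reasoned as follows: CrCl2 with monovalent cobalt from cyanocobalamin first turns the neopentyl iodide of 12 into a C9 alkylchromium (trivalent chromium; no β-hydrogen, inert to OH groups, unable to reach C6 through a four-membered ring), then reduces 19 to a 2-carboxyallylchromium that adds through C7 to the aldehyde of open form 11 (C6–C7 bond), after which the C6 alkoxide attacks the activated pseudo-ester carbonyl and expels C8 as a hemiacetal that collapses to aldehyde 21 and methanol, and the waiting C9–Cr bond adds to this aldehyde (C8–C9 bond). The closest known reactions are the chromium- or indium-mediated 2-(alkoxycarbonyl)allylation of aldehydes with 3-(bromomethyl)furan-2(5H)-one followed by translactonisation to trans-β,γ-disubstituted α-methylene-γ-butyrolactones, and the cobalt-catalysed formation of alkylchromium reagents from primary alkyl iodides with their aldehyde-selective addition (Nozaki–Hiyama–Kishi family); running them as one relay and using a 5-alkoxybutenolide as a latent aldehyde are new. The γ-lactone ring closes by 5-exo-trig acyl transfer and the cyclohexane ring by 6-exo-trig addition of C9 to the C8 carbonyl, while the temporary butenolide ring of 19 is opened. C6 should be set by Felkin–Anh attack anti to the quaternary C10 (isopropenyl as the medium group), C7 by the chair Zimmerman–Traxler transition state in which the butenolide ring holds C8 trans to the CH2–Cr carbon (anti adduct, hence the trans ring fusion), and C8 by the chair transition state of the ring closure on the rigid trans-fused lactone with the chromium alkoxide equatorial. The step needs the allylation to precede the alkylchromium addition, which is secured because C8 stays an acetal until the C6 alkoxide exists; it needs the C9 radical to be captured before its 1,2-vinyl shift, which the high CrCl2 concentration should secure; and it needs the Felkin-matched enantiomer of racemic 19 to react first, which the excess of 19 allows, its acetal centre being erased in any case.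

Step 11
Reactants: 22
Product: 23 [(3aR,4S,6R,7S,7aR)-4-acetoxy-6-ethenyl-3-methylidene-2-oxo-7-(prop-1-en-2-yl)octahydro-1-benzofuran-6-yl]methyl acetate
Conditions: Ac2O, pyridine, 4-(dimethylamino)pyridine (cat.), CH2Cl2, 0 °C → rt
Reagents that add atoms: acetic anhydride, CC(=O)OC(C)=O
Why: Nucleophile-catalysed acylation of the secondary C8 and the neopentyl C14 hydroxyl groups touches no stereocentre and caps the C8 hydroxyl before it can relactonise onto C12.

Step 12
Reactants: 23
Product: 24 [(3aR,4S,6R,7S,7aR)-4-acetoxy-6-ethenyl-7-(3-hydroxyprop-1-en-2-yl)-3-methylidene-2-oxooctahydro-1-benzofuran-6-yl]methyl acetate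
Conditions: SeO2 (30 mol %), t-BuOOH (3 equiv), CH2Cl2, 0 °C → rt
Reagents that add atoms: tert-butyl hydroperoxide, CC(C)(C)OO (terminal oxidant; the oxygen atom is passed on by catalytic SeO2)
Why: Riley-type allylic oxidation (ene reaction, then [2,3]-sigmatropic shift) should hydroxylate the methyl group of the isopropenyl alkene, because the vinyl group has no allylic hydrogen, the electron-poor methylene lactone is inert and the hindered allylic methine at C5 reacts more slowly than the methyl group.

Step 13
Reactants: 24
Product: 25 [(3aR,4S,6R,7R,7aR)-4-acetoxy-6-ethenyl-3-methylidene-2-oxo-7-(3-oxoprop-1-en-2-yl)octahydro-1-benzofuran-6-yl]methyl acetate (target)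
Conditions: MnO2 (activated, excess), CH2Cl2, rt
Reagents that add atoms: none
Why: Chemoselective MnO2 oxidation of the primary allylic alcohol to the conjugated aldehyde under neutral conditions should leave the acetates and the methylene lactone untouched.

**Compound list**

1 | 5-hydroxyfuran-2(5H)-one | OC1OC(=O)C=C1 | starting material
2 | (+)-menthol, (1S,2R,5S)-5-methyl-2-(propan-2-yl)cyclohexan-1-ol | O[C@H]1C[C@@H](C)CC[C@@H]1C(C)C | starting material
3 | (5S)-5-(menthyloxy)furan-2(5H)-one | O=C1C=C[C@@H](O[C@H]2C[C@@H](C)CC[C@@H]2C(C)C)O1 | intermediate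
4 | bromomagnesium (4R,5S)-5-(menthyloxy)-4-(prop-1-en-2-yl)-4,5-dihydrofuran-2-olate (isopropenyl trans to menthyloxy) | Br[Mg]OC1=C[C@H](C(C)=C)[C@@H](O[C@H]2C[C@@H](C)CC[C@@H]2C(C)C)O1 | intermediate
5 | (3R,4R,5S)-3-(1-hydroxyethyl)-5-(menthyloxy)-4-(prop-1-en-2-yl)oxolan-2-one (carbinol epimers; all-trans ring) | CC(O)[C@@H]1C(=O)O[C@H](O[C@H]2C[C@@H](C)CC[C@@H]2C(C)C)[C@H]1C(C)=C | intermediate
6 | methanesulfonate of 5 | CC(OS(C)(=O)=O)[C@@H]1C(=O)O[C@H](O[C@H]2C[C@@H](C)CC[C@@H]2C(C)C)[C@H]1C(C)=C | intermediate
7 | (3E,4S,5S)-3-ethylidene-5-(menthyloxy)-4-(prop-1-en-2-yl)oxolan-2-one | C/C=C1/C(=O)O[C@H](O[C@H]2C[C@@H](C)CC[C@@H]2C(C)C)[C@H]1C(C)=C | intermediate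
8 | lithium (4S,5S)-3-ethenyl-5-(menthyloxy)-4-(prop-1-en-2-yl)-4,5-dihydrofuran-2-olate | [Li]OC1=C(C=C)[C@H](C(C)=C)[C@@H](O[C@H]2C[C@@H](C)CC[C@@H]2C(C)C)O1 | intermediate
9 | (3S,4S,5S)-3-ethenyl-3-(iodomethyl)-5-(menthyloxy)-4-(prop-1-en-2-yl)oxolan-2-one (CH2I trans, vinyl cis to isopropenyl) | C=C[C@@]1(CI)C(=O)O[C@H](O[C@H]2C[C@@H](C)CC[C@@H]2C(C)C)[C@H]1C(C)=C | intermediate
10 | (2S,3S)-2-ethenyl-2-(iodomethyl)-3-(prop-1-en-2-yl)butane-1,4-diol | C=C[C@](CO)(CI)[C@@H](CO)C(C)=C | intermediate
11 | (2S,3S)-3-(hydroxymethyl)-3-(iodomethyl)-2-(prop-1-en-2-yl)pent-4-enal (open form of 12) | C=C[C@](CO)(CI)[C@@H](C=O)C(C)=C | intermediate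
12 | (3S,4S)-4-ethenyl-4-(iodomethyl)-3-(prop-1-en-2-yl)oxolan-2-ol (both anomers) | C=C[C@@]1(CI)COC(O)[C@H]1C(C)=C | intermediate
13 | furan-3-ylmethanol | OCc1ccoc1 | starting material
14 | lithium (2-lithiofuran-3-yl)methanolate | [Li]OCc1ccoc1[Li] | intermediate
15 | trimethyl{[2-(trimethylsilyl)furan-3-yl]methoxy}silane | C[Si](C)(C)OCc1ccoc1[Si](C)(C)C | intermediate
16 | [2-(trimethylsilyl)furan-3-yl]methanol | OCc1ccoc1[Si](C)(C)C | intermediate
17 | 5-hydroxy-3-(hydroxymethyl)furan-2(5H)-one (racemic) | OCC1=CC(O)OC1=O | intermediate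
18 | 3-(hydroxymethyl)-5-methoxyfuran-2(5H)-one (racemic) | COC1OC(=O)C(CO)=C1 | intermediate
19 | 3-(bromomethyl)-5-methoxyfuran-2(5H)-one (racemic) | COC1OC(=O)C(CBr)=C1 | intermediate
20 | (4S)-4-[(1R,2S,3S)-1-hydroxy-3-(hydroxymethyl)-3-(iodomethyl)-2-(prop-1-en-2-yl)pent-4-en-1-yl]-5-methoxy-3-methylideneoxolan-2-one (acetal epimers) | C=C[C@](CO)(CI)[C@@H]([C@@H](O)[C@@H]1C(=C)C(=O)OC1OC)C(C)=C | intermediate
21 | (2R,3S)-2-[(1S,2S)-2-(hydroxymethyl)-2-(iodomethyl)-1-(prop-1-en-2-yl)but-3-en-1-yl]-4-methylidene-5-oxooxolane-3-carbaldehyde | C=C[C@](CO)(CI)[C@@H]([C@H]1OC(=O)C(=C)[C@@H]1C=O)C(C)=C | intermediate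
22 | (3aR,4S,6R,7S,7aR)-6-ethenyl-4-hydroxy-6-(hydroxymethyl)-3-methylidene-7-(prop-1-en-2-yl)hexahydro-1-benzofuran-2(3H)-one | C=C[C@]1(CO)C[C@H](O)[C@H]2C(=C)C(=O)O[C@@H]2[C@H]1C(C)=C | intermediate
23 | [(3aR,4S,6R,7S,7aR)-4-acetoxy-6-ethenyl-3-methylidene-2-oxo-7-(prop-1-en-2-yl)octahydro-1-benzofuran-6-yl]methyl acetate | C=C[C@]1(COC(C)=O)C[C@H](OC(C)=O)[C@H]2C(=C)C(=O)O[C@@H]2[C@H]1C(C)=C | intermediate
24 | [(3aR,4S,6R,7S,7aR)-4-acetoxy-6-ethenyl-7-(3-hydroxyprop-1-en-2-yl)-3-methylidene-2-oxooctahydro-1-benzofuran-6-yl]methyl acetate | C=C[C@]1(COC(C)=O)C[C@H](OC(C)=O)[C@H]2C(=C)C(=O)O[C@@H]2[C@H]1C(=C)CO | intermediate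
25 | [(3aR,4S,6R,7R,7aR)-4-acetoxy-6-ethenyl-3-methylidene-2-oxo-7-(3-oxoprop-1-en-2-yl)octahydro-1-benzofuran-6-yl]methyl acetate | C=C[C@]1(COC(C)=O)C[C@H](OC(C)=O)[C@H]2C(=C)C(=O)O[C@@H]2[C@H]1C(=C)C=O | target

**Summary**

Total step count: 13 (branch to 12: steps 1–6; branch to 19: steps 7–9; union and endgame: steps 10–13).
Longest linear sequence: 10 steps (1–6, 10–13).

**Steps most likely to fail**

Step 10 (Proposed new method). The allylchromium species may lose its ring oxygen by β-elimination, the translactonisation may stall at the chromium alkoxide so that the aldehyde is never released, the released aldehyde may be allylated a second time, and the C9 radical may undergo 1,2-vinyl migration before chromium captures it. The fallback uses known reactions in separate operations; it sets out from 12 and returns at 22. Lactol 12 is allylated under aqueous Barbier conditions with indium metal and the parent reagent 3-(bromomethyl)furan-2(5H)-one (BrCC1=CCOC1=O), which should give the anti Felkin adduct (4R)-4-[(1R,2S,3S)-1-hydroxy-3-(hydroxymethyl)-3-(iodomethyl)-2-(prop-1-en-2-yl)pent-4-en-1-yl]-3-methylideneoxolan-2-one F1. DBU-mediated translactonisation should then give the trans-disubstituted lactone (4R,5R)-4-(hydroxymethyl)-5-[(1S,2S)-2-(hydroxymethyl)-2-(iodomethyl)-1-(prop-1-en-2-yl)but-3-en-1-yl]-3-methylideneoxolan-2-one F2. TEMPO with PhI(OAc)2 should oxidise the less hindered CH2OH (not the neopentyl one) to aldehyde 21, now isolated, and a separate cobalt-catalysed alkylchromium cyclisation (CrCl2, cat. cyanocobalamin, DMF) closes the C8–C9 bond to 22.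

Step 4. Deprotonation may occur at the doubly allylic ring C–H instead of the ethylidene methyl group (epimerisation of C5), the dienolate may be alkylated at its γ-terminus, facial control may be incomplete, or the base may metalate CH2I2. The fallback sets out from 5 and returns at 9. The alkoxide–enolate dianion of 5 (LiN(i-Pr)2, 2.2 equiv; Fráter–Seebach-type alkylation) is alkylated with CH2I2 anti to the isopropenyl group to give (3R,4S,5S)-3-(1-hydroxyethyl)-3-(iodomethyl)-5-(menthyloxy)-4-(prop-1-en-2-yl)oxolan-2-one F3. Its secondary carbinol, which has β-hydrogens only on the methyl group, is then dehydrated with Burgess reagent to the vinyl group of 9.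

Step 6. Oxidation may take place at the neopentyl carbinol (giving the regioisomeric lactol) or run on to the lactone. The fallback sets out from 9 and returns at 12; it uses the different oxidation levels of C14 and C6 in 9 instead of a regioselective oxidation. Acidic methanol with trimethyl orthoformate (HC(OMe)3, MeOH, cat. H2SO4) should open the pseudo-ester to the normal ester acetal, methyl (2S,3S)-3-(dimethoxymethyl)-2-ethenyl-2-(iodomethyl)-4-methylpent-4-enoate F4. Reduction with (i-Bu)2AlH should give (2S,3S)-3-(dimethoxymethyl)-2-ethenyl-2-(iodomethyl)-4-methylpent-4-en-1-ol F5, and mild aqueous acid (AcOH, THF, H2O) hydrolyses the acetal, which closes to lactol 12.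

Further compounds

F1 | step 10 | (4R)-4-[(1R,2S,3S)-1-hydroxy-3-(hydroxymethyl)-3-(iodomethyl)-2-(prop-1-en-2-yl)pent-4-en-1-yl]-3-methylideneoxolan-2-one | C=C[C@](CO)(CI)[C@@H]([C@@H](O)[C@@H]1C(=C)C(=O)OC1)C(C)=C
F2 | step 10 | (4R,5R)-4-(hydroxymethyl)-5-[(1S,2S)-2-(hydroxymethyl)-2-(iodomethyl)-1-(prop-1-en-2-yl)but-3-en-1-yl]-3-methylideneoxolan-2-one | C=C[C@](CO)(CI)[C@@H]([C@H]1OC(=O)C(=C)[C@@H]1CO)C(C)=C
F3 | step 4 | (3R,4S,5S)-3-(1-hydroxyethyl)-3-(iodomethyl)-5-(menthyloxy)-4-(prop-1-en-2-yl)oxolan-2-one | CC(O)[C@@]1(CI)C(=O)O[C@H](O[C@H]2C[C@@H](C)CC[C@@H]2C(C)C)[C@H]1C(C)=C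
F4 | step 6 | methyl (2S,3S)-3-(dimethoxymethyl)-2-ethenyl-2-(iodomethyl)-4-methylpent-4-enoate | C=C[C@](C(=O)OC)(CI)[C@@H](C(OC)OC)C(C)=C
F5 | step 6 | (2S,3S)-3-(dimethoxymethyl)-2-ethenyl-2-(iodomethyl)-4-methylpent-4-en-1-ol | C=C[C@](CO)(CI)[C@@H](C(OC)OC)C(C)=C
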